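**Plan**

1. Numbering (prostanoid): C1 is the ester carbon, C5/C6/C7 the oxygenated chain carbons, C8–C12 ring A (C9 ketone, C10 chlorine, C12 quaternary), C13–C20 the octenyl chain; ring B is the tetrahydrofuran O–C6–C7–C8–C12.
2. Retrosynthesis: remove the acetates and the chlorine, then cut C8–C12 (ring A) and O–C6 (ring B) together, giving an acyclic (Z)-ene-1,4-dione with a cis-5,6-epoxide; the enedione is a masked 2,5-disubstituted furan, cut at C7–C8 into a furylacetate and a cis-epoxy aldehyde.
3. Enabling feature: ring A is a 4-oxycyclopent-2-enone whose oxygen sits on quaternary C12 (aldol retron of a cis-enedione), and that same oxygen lies 1,4 to C6 across C8–C7, so the aldol oxygen can open a 5,6-epoxide 5-exo and close ring B in the same operation.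
4. Forward order: aldol union C7–C8, furan oxidation, domino closure of rings A and B, then enone epoxidation/HCl (chlorine in, helpers out) and acetylation.
5. Helpers: a tert-butoxycarbonyl group on C8 (makes C8 the only acidic carbon for the union and for regiospecific enolisation; leaves as CO2) and a silyl ether on O7 (blocks β-elimination; leaves with acid).
6. Stereochemistry: C5/C6 from Sharpless epoxidation of a (Z)-allylic alcohol (C6 is inverted in the key step), C7 from addition anti to the epoxide C–O bond, C8/C12 from substrate control in a reversible aldol followed by irreversible etherification; the (Z)-alkenes come from a Wittig reaction and a (Z)-allylic alcohol.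

Key step: step 12

**Route**

Step 1
Reactants: 1 (4-carboxybutyl)triphenylphosphonium bromide; 2 (tert-butyldimethylsilyloxy)acetaldehyde
Product: 4 (Z)-7-[(tert-butyldimethylsilyl)oxy]hept-5-enoic acid, via ylide 3 (not isolated)
Conditions: NaN(SiMe3)2 (2.1 equiv), THF, 0 °C; then 2, −78 °C to rt; aq. HCl to pH 4
Reagents that add atoms: none
Why: Wittig reaction of a non-stabilised ylide under salt-poor conditions should give the (Z)-C5=C6 alkene through the kinetically favoured cis-oxaphosphetane; no stereocentre is formed.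

Step 2
Reactants: 4 (Z)-7-[(tert-butyldimethylsilyl)oxy]hept-5-enoic acid
Product: 5 methyl (Z)-7-hydroxyhept-5-enoate
Conditions: HCl (1.25 M in MeOH), 0 °C to rt
Reagents that add atoms: methanol, CO
Why: Fischer esterification and acid methanolysis of the primary silyl ether should run in the same flask, and the (Z)-alkene and primary allylic alcohol are expected to tolerate this acidity.

Step 3
Reactants: 5 methyl (Z)-7-hydroxyhept-5-enoate
Product: 6 methyl 4-[(2R,3S)-3-(hydroxymethyl)oxiran-2-yl]butanoate
Conditions: Ti(Oi-Pr)4 (cat.), L-(+)-diethyl tartrate, t-BuOOH, 4 Å MS, CH2Cl2, −20 °C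
Reagents that add atoms: tert-butyl hydroperoxide, CC(C)(C)OO
Why: Sharpless asymmetric epoxidation with the L-(+)-tartrate should deliver oxygen to the face that gives the (2S,3R)-2,3-epoxy alcohol, setting C5 (R) and C6 (S, to be inverted in step 12) as a cis-epoxide; (Z)-allylic alcohols react more slowly than (E)-isomers, so long reaction time is planned.

Step 4
Reactants: 6 methyl 4-[(2R,3S)-3-(hydroxymethyl)oxiran-2-yl]butanoate
Product: 7 methyl 4-[(2R,3R)-3-formyloxiran-2-yl]butanoate
Conditions: TEMPO (cat.), PhI(OAc)2, CH2Cl2, rt; used without storage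
Reagents that add atoms: none
Why: nitroxyl-catalysed oxidation of the primary alcohol under near-neutral conditions should give the cis-epoxy aldehyde without epimerisation of the α-carbon or opening of the epoxide.

Step 5
Reactants: 8 (Z)-oct-2-en-1-ol
Product: 9 (Z)-1-bromooct-2-ene
Conditions: CBr4, PPh3, CH2Cl2, 0 °C
Reagents that add atoms: carbon tetrabromide, BrC(Br)(Br)Br
Why: Appel reaction; SN2 displacement at the primary carbon should keep the (Z)-geometry and avoid allylic transposition.

Step 6
Reactants: 10 furan; 9 (Z)-1-bromooct-2-ene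
Product: 12 2-[(Z)-oct-2-en-1-yl]furan, via 2-furyllithium 11 (not isolated)
Conditions: n-BuLi, THF, 0 °C; then 9, −78 °C to 0 °C
Reagents that add atoms: none
Why: α-lithiation of furan followed by SN2 alkylation with a primary allylic bromide should install the C13–C20 chain with the (Z)-alkene untouched.

Step 7
Reactants: 12 2-[(Z)-oct-2-en-1-yl]furan
Product: 13 2-bromo-5-[(Z)-oct-2-en-1-yl]furan
Conditions: NBS, DMF, −20 °C, dark
Reagents that add atoms: N-bromosuccinimide, BrN1C(=O)CCC1=O
Why: electrophilic aromatic bromination should occur at the free α-position of the furan, which is far more nucleophilic than the isolated alkene.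

Step 8
Reactants: 13 2-bromo-5-[(Z)-oct-2-en-1-yl]furan; 14 (2-tert-butoxy-2-oxoethyl)zinc chloride
Product: 15 tert-butyl 2-{5-[(Z)-oct-2-en-1-yl]furan-2-yl}acetate
Conditions: Pd(P(t-Bu)3)2 (cat.), THF, rt
Reagents that add atoms: none
Why: palladium-catalysed Negishi-type coupling of a Reformatsky reagent with a heteroaryl bromide (α-arylation of a zinc ester enolate) should attach C8 together with the tert-butoxycarbonyl helper.

Step 9
Reactants: 15 tert-butyl 2-{5-[(Z)-oct-2-en-1-yl]furan-2-yl}acetate; 7 methyl 4-[(2R,3R)-3-formyloxiran-2-yl]butanoate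
Product: 17 tert-butyl (3S)-3-hydroxy-3-[(2S,3R)-3-(4-methoxy-4-oxobutyl)oxiran-2-yl]-2-{5-[(Z)-oct-2-en-1-yl]furan-2-yl}propanoate (both C8 epimers), via lithium enolate 16 (not isolated)
Conditions: LiN(i-Pr)2, THF, −78 °C; then 7, −78 °C; AcOH quench at −78 °C
Reagents that add atoms: none
Why: aldol addition of the ester enolate to the aldehyde forms C7–C8, and C7 (S) should arise by attack anti to the epoxide C–O bond with the nucleophile passing the C6 hydrogen (polar 1,2-induction, anti epoxy alcohol); C8 is formed as a mixture that does not matter because it becomes an enolate carbon in step 12, and the minor C7 epimer is removed by chromatography.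

Step 10
Reactants: 17 the aldol adduct
Product: 18 tert-butyl (3S)-3-[(tert-butyldimethylsilyl)oxy]-3-[(2R,3R)-3-(4-methoxy-4-oxobutyl)oxiran-2-yl]-2-{5-[(Z)-oct-2-en-1-yl]furan-2-yl}propanoate
Conditions: TBSOTf, 2,6-lutidine, CH2Cl2, −78 °C
Reagents that add atoms: tert-butyldimethylsilyl triflate, CC(C)(C)[Si](C)(C)OS(=O)(=O)C(F)(F)F
Why: silylation of the secondary alcohol under non-nucleophilic conditions should spare the epoxide and both esters, and turns O7 into a poor leaving group so that retro-aldol, epoxide migration and β-elimination are blocked in the later steps.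

Step 11
Reactants: 18 the silyl ether
Product: 20 (Z)-ene-1,4-dione (C9 and C12 ketones on the (Z)-C10=C11 alkene; C8 tert-butoxycarbonyl; 7-silyloxy; cis-5,6-epoxide; C1 methyl ester), via endoperoxide 19 (not isolated)
Conditions: O2, tetraphenylporphyrin (cat.), visible light, CH2Cl2, −78 °C; then Me2S, −78 °C to 0 °C; used at once
Reagents that add atoms: oxygen, O=O
Why: (4+2) cycloaddition of singlet oxygen to the 2,5-disubstituted furan and reductive O–O cleavage should unmask the enedione with the (Z)-geometry dictated by the furan ring; the furan reacts much faster with singlet oxygen than the isolated alkene.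

Step 12
Reactants: 20 the (Z)-ene-1,4-dione
Product: 23 tert-butyl 2-(1-acetoxy-5-methoxy-5-oxopentyl)-3-[(tert-butyldimethylsilyl)oxy]-6a-[(Z)-oct-2-en-1-yl]-4-oxo-2,3-dihydro-4H-cyclopenta[b]furan-3a(6aH)-carboxylate (C5, C6, C7, C12 as in 28; ester on C8 where 28 has hydrogen), via cis ketol 21 (not isolated), via hydroxy ester 22 (not isolated)
Conditions: Zn(OTf)2, i-Pr2NEt, CH2Cl2/MeCN, −20 °C to rt; then Ac2O, DMAP (cat.), 0 °C
Reagents that add atoms: acetic anhydride, CC(=O)OC(C)=O
Why: Zinc/amine soft enolisation removes the only strongly acidic proton (C8–H of the β-keto ester, so C13 is left alone) and the C8 enolate adds to the C12 ketone (5-enolexo-exo-trig aldol, ring A, C8–C12), after which the new zinc-bound C12 oxygen opens the Lewis-acid-activated cis-epoxide at C6 by SN2 (5-exo-tet, ring B, O–C6). The closest known reaction types are the base-induced cyclisation of furan-derived (Z)-ene-1,4-diones to 4-hydroxycyclopent-2-enones and the 5-exo cyclisation of 4,5-epoxy alcohols to tetrahydrofurans. C6 is set by inversion at the epoxide carbon and C5 keeps the epoxide oxygen with retention, both fixed by the epoxide of step 3. C8 and C12 are set relative to C7 because the aldol is reversible whereas the etherification is not: only a ketol with the C12 oxygen cis to the C7 branch can close, and of the two such ketols the one that puts the silyloxy group and the C5 chain on the convex face of the cis-fused bicyclo[3.3.0] skeleton should close faster. The step needs carbonyl addition at C12 to outrun attack of the enolate oxygen or the ester carbonyl on the epoxide, and 5-exo to beat 6-endo opening; metal chelation of the β-keto ester oxygens, the much faster aldol and the unbiased disubstituted epoxide should secure this. Acetylation of the freed C5 hydroxyl in the same flask prevents δ-lactonisation onto the C1 methyl ester.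

Step 13
Reactants: 23 the bicyclic enone
Product: 24 the 10,11-epoxy ketone of 23 (epoxide configuration not defined)
Conditions: t-BuOOH, DBU, CH2Cl2, 0 °C to rt
Reagents that add atoms: tert-butyl hydroperoxide, CC(C)(C)OO
Why: nucleophilic (Weitz–Scheffer) epoxidation should select the electron-poor enone over the isolated (Z)-alkene, and the substrate has no enolisable position (C8 is quaternary); the epoxide configuration is irrelevant because both carbons return to sp2 in step 14.

Step 14
Reactants: 24 the epoxy ketone
Product: 27 methyl (5R)-5-acetoxy-5-[5-chloro-3-hydroxy-6a-[(Z)-oct-2-en-1-yl]-4-oxo-3,3a,4,6a-tetrahydro-2H-cyclopenta[b]furan-2-yl]pentanoate (ring stereocentres as in 28), via chlorohydrin 25 (not isolated), via keto acid 26 (not isolated)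
Conditions: HCl (4 M in 1,4-dioxane), CH2Cl2, 0 °C to 40 °C
Reagents that add atoms: hydrogen chloride, Cl
Why: chloride should open the α,β-epoxy ketone at the activated α-carbon C10 (C11 is neopentyl) and the β-hydroxy ketone dehydrates to the 2-chloro-enone, while the same acid cleaves the tert-butyl ester and the silyl ether and the β-keto acid decarboxylates through its enol, whose protonation at C8 can only give the cis ring fusion (8S).

Step 15
Reactants: 27 the 7-hydroxy chloro-enone
Product: 28 methyl (5R)-5-acetoxy-5-[(2S,3S,3aS,6aR)-3-acetoxy-5-chloro-6a-[(Z)-oct-2-en-1-yl]-4-oxo-3,3a,4,6a-tetrahydro-2H-cyclopenta[b]furan-2-yl]pentanoate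
Conditions: Ac2O, pyridine, DMAP (cat.), CH2Cl2, 0 °C
Reagents that add atoms: acetic anhydride, CC(=O)OC(C)=O
Why: O-acetylation of the remaining secondary alcohol at low temperature changes no stereocentre, and elimination of the 7-acetate is disfavoured because it would place a double bond at the ring fusion.

**Compound list**

1 | (4-carboxybutyl)triphenylphosphonium bromide | OC(=O)CCCC[P+](c1ccccc1)(c1ccccc1)c1ccccc1.[Br-] | starting material
2 | (tert-butyldimethylsilyloxy)acetaldehyde | O=CCO[Si](C)(C)C(C)(C)C | starting material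
3 | sodium 5-(triphenylphosphoranylidene)pentanoate (ylide, not isolated) | [Na+].[O-]C(=O)CCCC=P(c1ccccc1)(c1ccccc1)c1ccccc1 | intermediate
4 | (Z)-7-[(tert-butyldimethylsilyl)oxy]hept-5-enoic acid | OC(=O)CCC/C=C\CO[Si](C)(C)C(C)(C)C | intermediate
5 | methyl (Z)-7-hydroxyhept-5-enoate | COC(=O)CCC/C=C\CO | intermediate
6 | methyl 4-[(2R,3S)-3-(hydroxymethyl)oxiran-2-yl]butanoate | OC[C@H]1[C@@H](CCCC(=O)OC)O1 | intermediate
7 | methyl 4-[(2R,3R)-3-formyloxiran-2-yl]butanoate | O=C[C@H]1[C@@H](CCCC(=O)OC)O1 | intermediate
8 | (Z)-oct-2-en-1-ol | CCCCC/C=C\CO | starting material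
9 | (Z)-1-bromooct-2-ene | CCCCC/C=C\CBr | intermediate
10 | furan | c1ccoc1 | starting material
11 | 2-furyllithium (not isolated) | [Li]c1ccco1 | intermediate
12 | 2-[(Z)-oct-2-en-1-yl]furan | CCCCC/C=C\Cc1ccco1 | intermediate
13 | 2-bromo-5-[(Z)-oct-2-en-1-yl]furan | CCCCC/C=C\Cc1ccc(Br)o1 | intermediate
14 | (2-tert-butoxy-2-oxoethyl)zinc chloride | CC(C)(C)OC(=O)C[Zn]Cl | starting material
15 | tert-butyl 2-{5-[(Z)-oct-2-en-1-yl]furan-2-yl}acetate | CCCCC/C=C\Cc1ccc(CC(=O)OC(C)(C)C)o1 | intermediate
16 | lithium enolate of 15 (not isolated) | CCCCC/C=C\Cc1ccc(C=C(O[Li])OC(C)(C)C)o1 | intermediate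
17 | tert-butyl (3S)-3-hydroxy-3-[(2S,3R)-3-(4-methoxy-4-oxobutyl)oxiran-2-yl]-2-{5-[(Z)-oct-2-en-1-yl]furan-2-yl}propanoate (C8 epimers) | CCCCC/C=C\Cc1ccc(o1)C(C(=O)OC(C)(C)C)[C@H](O)[C@H]2[C@@H](CCCC(=O)OC)O2 | intermediate
18 | tert-butyldimethylsilyl ether of 17 | CCCCC/C=C\Cc1ccc(o1)C(C(=O)OC(C)(C)C)[C@H](O[Si](C)(C)C(C)(C)C)[C@H]2[C@@H](CCCC(=O)OC)O2 | intermediate
19 | furan endoperoxide of 18 (2,3,7-trioxabicyclo[2.2.1]hept-5-ene, bridgeheads C9 and C12; not isolated) | CCCCC/C=C\CC12C=CC(OO1)(O2)C(C(=O)OC(C)(C)C)[C@H](O[Si](C)(C)C(C)(C)C)[C@H]3[C@@H](CCCC(=O)OC)O3 | intermediate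
20 | (Z)-ene-1,4-dione β-keto ester (C9/C12 diketone, cis-5,6-epoxide, 7-silyloxy) | CCCCC/C=C\CC(=O)/C=C\C(=O)C(C(=O)OC(C)(C)C)[C@H](O[Si](C)(C)C(C)(C)C)[C@H]1[C@@H](CCCC(=O)OC)O1 | intermediate
21 | cis ketol (4-hydroxycyclopent-2-enone, C12 hydroxyl cis to the C7 branch; not isolated) | CCCCC/C=C\C[C@]1(O)C=CC(=O)[C@@]1(C(=O)OC(C)(C)C)[C@H](O[Si](C)(C)C(C)(C)C)[C@H]2[C@@H](CCCC(=O)OC)O2 | intermediate
22 | bicyclic 5-hydroxy ester (rings A and B closed; not isolated) | CCCCC/C=C\C[C@]12C=CC(=O)[C@@]1(C(=O)OC(C)(C)C)[C@H](O[Si](C)(C)C(C)(C)C)[C@H]([C@@H](CCCC(=O)OC)O)O2 | intermediate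
23 | bicyclic 5-acetate (8-tert-butoxycarbonyl, 7-silyloxy enone) | CCCCC/C=C\C[C@]12C=CC(=O)[C@@]1(C(=O)OC(C)(C)C)[C@H](O[Si](C)(C)C(C)(C)C)[C@H]([C@@H](CCCC(=O)OC)OC(C)=O)O2 | intermediate
24 | 10,11-epoxy ketone of 23 | CCCCC/C=C\C[C@]12C3OC3C(=O)[C@@]1(C(=O)OC(C)(C)C)[C@H](O[Si](C)(C)C(C)(C)C)[C@H]([C@@H](CCCC(=O)OC)OC(C)=O)O2 | intermediate
25 | 10-chloro-11-hydroxy ketone (chlorohydrin; not isolated) | CCCCC/C=C\C[C@]12C(O)C(Cl)C(=O)[C@@]1(C(=O)OC(C)(C)C)[C@H](O[Si](C)(C)C(C)(C)C)[C@H]([C@@H](CCCC(=O)OC)OC(C)=O)O2 | intermediate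
26 | 10-chloro-enone 8-carboxylic acid with free 7-hydroxyl (β-keto acid; not isolated) | CCCCC/C=C\C[C@]12C=C(Cl)C(=O)[C@@]1(C(=O)O)[C@H](O)[C@H]([C@@H](CCCC(=O)OC)OC(C)=O)O2 | intermediate
27 | 7-hydroxy 10-chloro-enone 5-acetate | CCCCC/C=C\C[C@]12C=C(Cl)C(=O)[C@H]1[C@H](O)[C@H]([C@@H](CCCC(=O)OC)OC(C)=O)O2 | intermediate
28 | methyl (5R)-5-acetoxy-5-[(2S,3S,3aS,6aR)-3-acetoxy-5-chloro-6a-[(Z)-oct-2-en-1-yl]-4-oxo-3,3a,4,6a-tetrahydro-2H-cyclopenta[b]furan-2-yl]pentanoate | CCCCC/C=C\C[C@]12C=C(Cl)C(=O)[C@H]1[C@H](OC(C)=O)[C@H]([C@@H](CCCC(=O)OC)OC(C)=O)O2 | target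

**Summary**

Total steps: 15. Longest linear sequence: 11 steps (steps 1–4 then 9–15; the furan branch, steps 5–8 then 9–15, is equally long).

Steps most likely to fail:

1. Step 12. What may go wrong: the metal enolate oxygen or the tert-butyl ester carbonyl may attack the activated epoxide before the aldol; the trans ketol may accumulate without recycling; the freed C5 hydroxyl may lactonise. Fallback (sets out from 20, comes back at 23): the domino is given up for two separate ring closures with a different mode for the C–O bond. Catalytic Et3N in CH2Cl2 at −20 °C effects only the aldol; the cis ketol 21 is isolated and the trans ketol F1 is returned to the amine to re-equilibrate by retro-aldol. Ketol 21 is then closed by Brønsted-acid-catalysed 5-exo epoxy-alcohol cyclisation (camphorsulfonic acid, CH2Cl2, 0 °C) to 22, which is acetylated at once (Ac2O, pyridine) to 23.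

2. Step 14. What may go wrong: one acid treatment must carry five events, and acid-induced dehydration across C7–C8, loss of the 5-acetate or incomplete dehydration of the chlorohydrin may erode the material. Fallback (sets out from 24, comes back at 27): the events are staged with orthogonal reagents. LiCl with a sulfonic acid resin in acetone converts the epoxy ketone into the chloro-enone F2 with the tert-butyl ester and silyl ether still in place. CF3CO2H in wet CH2Cl2 (0 °C to rt) then removes both helpers and the β-keto acid decarboxylates to 27.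

3. Step 9. What may go wrong: poor facial selectivity in the addition to the cis-epoxy aldehyde (too much of the C7 epimer), and epimerisation of the sensitive aldehyde under the basic conditions. Fallback (sets out from the crude mixture of 17 and its C7 epimer, comes back at 17): the C7 stereocentre is erased and reset by reduction instead of by carbonyl addition. Dess–Martin periodinane oxidises the mixture to the β-keto ester F3, and chelation-controlled reduction of this α,β-epoxy ketone with Zn(BH4)2 (Et2O, −20 °C) should return the anti epoxy alcohol 17.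

Further compounds
F1 | step 12 | trans ketol (C12 epimer of 21, hydroxyl trans to the C7 branch) | CCCCC/C=C\C[C@@]1(O)C=CC(=O)[C@@]1(C(=O)OC(C)(C)C)[C@H](O[Si](C)(C)C(C)(C)C)[C@H]2[C@@H](CCCC(=O)OC)O2
F2 | step 14 | 10-chloro-enone with tert-butyl ester and silyl ether retained | CCCCC/C=C\C[C@]12C=C(Cl)C(=O)[C@@]1(C(=O)OC(C)(C)C)[C@H](O[Si](C)(C)C(C)(C)C)[C@H]([C@@H](CCCC(=O)OC)OC(C)=O)O2
F3 | step 9 | C7 ketone of 17 (β-keto ester, cis-epoxide retained) | CCCCC/C=C\Cc1ccc(o1)C(C(=O)OC(C)(C)C)C(=O)[C@H]2[C@@H](CCCC(=O)OC)O2
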